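**Retrosynthetic overview**
1. The furofuran core is bought intact as (+)-syringaresinol, so no ring is formed in the route. The target is this core carrying three guaiacylglycerol units through C8–O–aryl bonds: unit A (erythro, 7R,8S) on one core phenol, unit B (threo, 7S,8S) on the other, unit C (erythro, 7S,8R) on O-4 of unit B.
2. Each unit is cut at C7–C8 (Evans syn-aldol of an aryloxyacetyl oxazolidinone with a vanillin-type aldehyde; syn = threo) and at ArO–CH2 (phenol alkylation with a chloroacetyl oxazolidinone). The erythro units come from syn adducts by Mitsunobu inversion at C7.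
3. Order: statistical mono-alkylation of the core; aldol for unit B with an aldehyde that already carries the imide for unit C; silylation; fluoride-triggered alkylation of the second core phenol; one double aldol that consumes two molecules of silylated vanillin and builds units A and C together.
4. End game: LiBH4 removal of all three auxiliaries, double Mitsunobu inversion (C7 of A and C), ester methanolysis, fluoride desilylation.

Assumption: (+)-syringaresinol (7S,7'S,8R,8'R) and both enantiomers of 4-benzyl-3-(chloroacetyl)oxazolidin-2-one are bought as catalogue compounds.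

Shorthand in names: core = syringaresinol skeleton with phenol oxygens O-4 and O-4' (homotopic in 5); unit A sits on core O-4, unit B on core O-4', unit C on O-4 of the unit-B ring; in each unit C7 = benzylic C–O, C8 = C–OAr, C9 = terminal carbon; Xc = 4-benzyl-2-oxooxazolidin-3-yl. At the imide stage the chain is named as a propanoyl group (C2 = C8, C3 = C7).

**Step 1**
Reactants: 1 vanillin (4-hydroxy-3-methoxybenzaldehyde); 2 4-benzyl-3-(chloroacetyl)oxazolidin-2-one (the enantiomer that gives the 2S,3R aldol of unit C in step 7)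
Product: 3 4-benzyl-3-[(4-formyl-2-methoxyphenoxy)acetyl]oxazolidin-2-one
Conditions: K2CO3 (1.5 equiv), NaI (0.1 equiv), acetone, rt to 40 °C
Reagents that add atoms: none
Why: Williamson ether synthesis (SN2) of the weakly basic vanillin phenoxide at the doubly activated CH2Cl of the α-chloro imide, which forms no stereocentre and leaves the auxiliary centre untouched.

**Step 2**
Reactants: 1 vanillin
Product: 4 3-methoxy-4-(triisopropylsilyloxy)benzaldehyde
Conditions: TIPSCl (1.2 equiv), imidazole (2.5 equiv), DMF, rt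
Reagents that add atoms: triisopropylsilyl chloride, CC(C)[Si](Cl)(C(C)C)C(C)C
Why: Imidazole-promoted silylation of the phenol gives an aryl TIPS ether that is stable to boron aldol, LiBH4, Mitsunobu and carbonate/methanol conditions and is removed only by fluoride.

**Step 3**
Reactants: 5 (+)-syringaresinol; 6 4-benzyl-3-(chloroacetyl)oxazolidin-2-one (the enantiomer that gives the 2R,3S aldol in step 4)
Product: 7 mono-imide (core O-4'–CH2C(=O)–Xc; core 4-OH free)
Conditions: 6 (0.9 equiv), K2CO3 (1.1 equiv), NaI (0.1 equiv), DMF, rt; recovered 5 recycled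
Reagents that add atoms: none
Why: The same SN2 O-alkylation as in step 1, run with a deficit of 6, desymmetrises the C2-symmetric bisphenol statistically (about 40–45% of 7 expected, 5 recovered) without forming a stereocentre.

**Step 4**
Reactants: 7 mono-imide; 3 aldehyde
Product: 10 unit-B aldol imide (core O-4' is the 2-aryloxy oxygen of a (2R,3S)-3-hydroxy-3-aryl-propanoyl-Xc; aryl O-4 bears CH2C(=O)–Xc; core 4-OH free), via Z-boron enolate 8 (not isolated), via boron aldolate 9 (not isolated)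
Conditions: Bu2BOTf (2.2 equiv), iPr2NEt (2.6 equiv), CH2Cl2, 0 °C; then 3 (1.2 equiv), −78 to 0 °C; then pH 7 buffer (NaH2PO4/Na2HPO4), MeOH, 30% H2O2, 0 °C
Reagents that add atoms: none
Why: Evans syn-aldol in which the Z-boron enolate reacts through a Zimmerman–Traxler chair on the face left open by the benzyl group of the chosen enantiomer of the auxiliary, setting C8 and C7 of unit B together as the syn (= threo, final 7S,8S) pair, while the second equivalent of Bu2BOTf masks the free phenol as a borinate that the work-up releases.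

**Step 5**
Reactants: 10 unit-B aldol imide
Product: 11 bis-TBS ether of 10 (TBS on core O-4 and on O-7 of unit B)
Conditions: TBSOTf (3 equiv), 2,6-lutidine (4 equiv), CH2Cl2, −78 to 0 °C
Reagents that add atoms: tert-butyldimethylsilyl triflate, CC(C)(C)[Si](C)(C)OS(=O)(=O)C(F)(F)F
Why: Silyl triflate silylation caps both the phenol and the hindered aldol hydroxyl under lutidine-buffered low-temperature conditions that avoid retro-aldol, so no stereocentre changes.

**Step 6**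
Reactants: 11 bis-TBS ether; 6 4-benzyl-3-(chloroacetyl)oxazolidin-2-one
Product: 13 tris-imide (core O-4–CH2C(=O)–Xc; unit B as in 11), via caesium phenoxide 12 (not isolated)
Conditions: CsF (2.5 equiv), 6 (1.5 equiv), NaI (0.2 equiv), DMF, 0 °C to rt
Reagents that add atoms: none
Why: Fluoride cleaves the aryl O–Si bond far faster than the secondary alkyl O–Si bond and the phenoxide set free is alkylated in situ (desilylative Williamson etherification), while allylic 1,3-strain keeps the α-branched unit-B imide from enolising so no stereocentre changes.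

**Step 7**
Reactants: 13 tris-imide; 4 3-methoxy-4-(triisopropylsilyloxy)benzaldehyde (two molecules are incorporated, one at each glycolyl imide)
Product: 16 bis-aldol tris-imide (unit A: (2R,3S)-3-hydroxy-propanoyl-Xc on core O-4; unit C: (2S,3R)-3-hydroxy-propanoyl-Xc on O-4 of unit B; both new aryls 3-methoxy-4-TIPS-oxyphenyl), via bis-boron enolate 14 (not isolated), via bis-boron aldolate 15 (not isolated)
Conditions: Bu2BOTf (2.4 equiv), iPr2NEt (2.8 equiv), CH2Cl2, 0 °C; then 4 (3 equiv), −78 to 0 °C; then pH 7 buffer (NaH2PO4/Na2HPO4), MeOH, 30% H2O2, 0 °C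
Reagents that add atoms: second molecule of aldehyde 4 (3-methoxy-4-(triisopropylsilyloxy)benzaldehyde), O=Cc1ccc(O[Si](C(C)C)(C(C)C)C(C)C)c(OC)c1
Why: Two Evans syn-aldol additions in one flask, one molecule of 4 adding to each of the two glycolyl Z-boron enolates through a Zimmerman–Traxler chair controlled by its own auxiliary, set unit A as (7S,8R) and unit C as (7R,8S), each from the enantiomer of the auxiliary that gives the drawn configuration, while allylic 1,3-strain keeps the α-branched unit-B imide from enolising.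

**Step 8**
Reactants: 16 bis-aldol tris-imide
Product: 17 pentaol (all three C9 = CH2OH; unit A (7S,8S) and unit C (7R,8R) as 7,9-diols; unit B (7S,8S) with 7-OTBS and 9-OH)
Conditions: LiBH4 (9 equiv), MeOH (9 equiv), THF, 0 °C
Reagents that add atoms: none
Why: Reductive cleavage of the three N-acyl oxazolidinones by LiBH4 gives the primary alcohols and leaves silyl ethers, aryl ethers and every stereocentre untouched.

**Step 9**
Reactants: 17 pentaol
Product: 18 penta(4-nitrobenzoate) (esters on O-7 and O-9 of units A and C and on O-9 of unit B; unit A now (7R,8S), unit C now (7S,8R))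
Conditions: 4-nitrobenzoic acid (10 equiv), PPh3 (10 equiv), DIAD (10 equiv), THF, 0 °C to rt
Reagents that add atoms: 4-nitrobenzoic acid, OC(=O)c1ccc(cc1)[N+](=O)[O-]
Why: Mitsunobu reaction in which the three primary alcohols are esterified without stereochemical consequence and the two free benzylic alcohols are displaced by 4-nitrobenzoate in an SN2 step with inversion (A-7 from S to R, C-7 from R to S), turning both threo units into erythro units while the silylated O-7 of unit B keeps its configuration.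

**Step 10**
Reactants: 18 penta(4-nitrobenzoate)
Product: 19 trisilyl ether of the target (4-O-TIPS on the rings of units A and C; 7-O-TBS on unit B; all other OH free)
Conditions: K2CO3 (cat.), MeOH/THF 1:1, 0 °C to rt
Reagents that add atoms: none
Why: Carbonate-catalysed transesterification removes the five activated esters by acyl–oxygen cleavage (retention at C7), and the aryl TIPS ethers stay on so that no phenoxide can expel a benzylic ester as a quinone methide.

**Step 11**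
Reactants: 19 trisilyl ether of the target
Product: 20 target CNP0316493.3
Conditions: TBAF (4 equiv), AcOH (4 equiv), THF, 0 °C to rt
Reagents that add atoms: none
Why: Fluoride-mediated desilylation cleaves the two aryl TIPS ethers and the benzylic TBS ether under acetic acid-buffered conditions that do not epimerise the benzylic carbinols or the furofuran, so no stereocentre is affected.

**Compound list**
1 | vanillin (4-hydroxy-3-methoxybenzaldehyde) | O=Cc1ccc(O)c(OC)c1 | starting material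
2 | 4-benzyl-3-(chloroacetyl)oxazolidin-2-one (the enantiomer for unit C; auxiliary stereochemistry not shown here or in any structure below) | O=C(CCl)N1C(Cc2ccccc2)COC1=O | starting material
3 | 4-benzyl-3-[(4-formyl-2-methoxyphenoxy)acetyl]oxazolidin-2-one | O=Cc1ccc(OCC(=O)N2C(Cc3ccccc3)COC2=O)c(OC)c1 | intermediate
4 | 3-methoxy-4-(triisopropylsilyloxy)benzaldehyde | O=Cc1ccc(O[Si](C(C)C)(C(C)C)C(C)C)c(OC)c1 | intermediate
5 | (+)-syringaresinol, 4,4'-[(1S,3aR,4S,6aR)-tetrahydro-1H,3H-furo[3,4-c]furan-1,4-diyl]bis(2,6-dimethoxyphenol), lignan numbering (7S,7'S,8R,8'R) | Oc1c(OC)cc([C@H]2OC[C@H]3[C@@H]2CO[C@@H]3c2cc(OC)c(O)c(OC)c2)cc1OC | starting material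
6 | 4-benzyl-3-(chloroacetyl)oxazolidin-2-one (the enantiomer for units A and B, opposite to 2) | O=C(CCl)N1C(Cc2ccccc2)COC1=O | starting material
7 | mono-imide: syringaresinol with O-4' alkylated as O–CH2C(=O)–Xc, 4-OH free | Oc1c(OC)cc([C@H]2OC[C@H]3[C@@H]2CO[C@@H]3c2cc(OC)c(OCC(=O)N6C(Cc7ccccc7)COC6=O)c(OC)c2)cc1OC | intermediate
8 | Z-boron enolate of 7: O-4'–CH=C(OBBu2)–Xc with ArO cis to OB; core O-4 as O–BBu2 | CCCCB(CCCC)Oc1c(OC)cc([C@H]2OC[C@H]3[C@@H]2CO[C@@H]3c2cc(OC)c(O/C=C(\OB(CCCC)CCCC)N6C(Cc7ccccc7)COC6=O)c(OC)c2)cc1OC | intermediate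
9 | boron aldolate: 10 with O-7 of unit B and core O-4 each bound to BBu2 | CCCCB(CCCC)Oc1c(OC)cc([C@H]2OC[C@H]3[C@@H]2CO[C@@H]3c2cc(OC)c(O[C@@H](C(=O)N6C(Cc7ccccc7)COC6=O)[C@@H](OB(CCCC)CCCC)c4ccc(OCC(=O)N6C(Cc7ccccc7)COC6=O)c(OC)c4)c(OC)c2)cc1OC | intermediate
10 | unit-B aldol imide: syringaresinol (4-OH free) whose O-4' is the 2-aryloxy oxygen of a (2R,3S)-3-hydroxy-3-aryl-propanoyl-Xc; aryl = 3-methoxy-4-[2-oxo-2-(Xc)ethoxy]phenyl | Oc1c(OC)cc([C@H]2OC[C@H]3[C@@H]2CO[C@@H]3c2cc(OC)c(O[C@@H](C(=O)N6C(Cc7ccccc7)COC6=O)[C@@H](O)c4ccc(OCC(=O)N6C(Cc7ccccc7)COC6=O)c(OC)c4)c(OC)c2)cc1OC | intermediate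
11 | bis-TBS ether of 10: TBS on core O-4 and on O-7 of unit B | CC(C)(C)[Si](C)(C)Oc1c(OC)cc([C@H]2OC[C@H]3[C@@H]2CO[C@@H]3c2cc(OC)c(O[C@@H](C(=O)N6C(Cc7ccccc7)COC6=O)[C@@H](O[Si](C)(C)C(C)(C)C)c4ccc(OCC(=O)N6C(Cc7ccccc7)COC6=O)c(OC)c4)c(OC)c2)cc1OC | intermediate
12 | caesium phenoxide of 11: core O-4 as O− Cs+, O-7 TBS ether of unit B kept | [Cs+].[O-]c1c(OC)cc([C@H]2OC[C@H]3[C@@H]2CO[C@@H]3c2cc(OC)c(O[C@@H](C(=O)N6C(Cc7ccccc7)COC6=O)[C@@H](O[Si](C)(C)C(C)(C)C)c4ccc(OCC(=O)N6C(Cc7ccccc7)COC6=O)c(OC)c4)c(OC)c2)cc1OC | intermediate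
13 | tris-imide: 12 alkylated at core O-4 as O–CH2C(=O)–Xc | O=C(COc1c(OC)cc([C@H]2OC[C@H]3[C@@H]2CO[C@@H]3c2cc(OC)c(O[C@@H](C(=O)N6C(Cc7ccccc7)COC6=O)[C@@H](O[Si](C)(C)C(C)(C)C)c4ccc(OCC(=O)N6C(Cc7ccccc7)COC6=O)c(OC)c4)c(OC)c2)cc1OC)N1C(Cc2ccccc2)COC1=O | intermediate
14 | bis(Z-boron enolate) of 13: both ArO–CH2C(=O)Xc groups as ArO–CH=C(OBBu2)Xc, ArO cis to OB | c1(O/C=C(\OB(CCCC)CCCC)N6C(Cc7ccccc7)COC6=O)c(OC)cc([C@H]2OC[C@H]3[C@@H]2CO[C@@H]3c2cc(OC)c(O[C@@H](C(=O)N6C(Cc7ccccc7)COC6=O)[C@@H](O[Si](C)(C)C(C)(C)C)c4ccc(O/C=C(\OB(CCCC)CCCC)N6C(Cc7ccccc7)COC6=O)c(OC)c4)c(OC)c2)cc1OC | intermediate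
15 | bis(boron aldolate): 16 with O-7 of units A and C as O–BBu2 | c1(O[C@@H](C(=O)N6C(Cc7ccccc7)COC6=O)[C@@H](OB(CCCC)CCCC)c4ccc(O[Si](C(C)C)(C(C)C)C(C)C)c(OC)c4)c(OC)cc([C@H]2OC[C@H]3[C@@H]2CO[C@@H]3c2cc(OC)c(O[C@@H](C(=O)N6C(Cc7ccccc7)COC6=O)[C@@H](O[Si](C)(C)C(C)(C)C)c4ccc(O[C@H](C(=O)N6C(Cc7ccccc7)COC6=O)[C@H](OB(CCCC)CCCC)c5ccc(O[Si](C(C)C)(C(C)C)C(C)C)c(OC)c5)c(OC)c4)c(OC)c2)cc1OC | intermediate
16 | bis-aldol tris-imide: core O-4 is the 2-aryloxy oxygen of a (2R,3S)-3-hydroxy-3-[3-methoxy-4-(TIPS-oxy)phenyl]propanoyl-Xc (unit A); O-4 of unit B is that of the (2S,3R)-isomer on the opposite enantiomer of Xc (unit C); unit B as in 13 | c1(O[C@@H](C(=O)N6C(Cc7ccccc7)COC6=O)[C@@H](O)c4ccc(O[Si](C(C)C)(C(C)C)C(C)C)c(OC)c4)c(OC)cc([C@H]2OC[C@H]3[C@@H]2CO[C@@H]3c2cc(OC)c(O[C@@H](C(=O)N6C(Cc7ccccc7)COC6=O)[C@@H](O[Si](C)(C)C(C)(C)C)c4ccc(O[C@H](C(=O)N6C(Cc7ccccc7)COC6=O)[C@H](O)c5ccc(O[Si](C(C)C)(C(C)C)C(C)C)c(OC)c5)c(OC)c4)c(OC)c2)cc1OC | intermediate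
17 | pentaol: all C9 = CH2OH; unit A (7S,8S) 7,9-diol; unit B (7S,8S) 7-OTBS 9-OH; unit C (7R,8R) 7,9-diol; two aryl OTIPS | c1(O[C@@H](CO)[C@@H](O)c4ccc(O[Si](C(C)C)(C(C)C)C(C)C)c(OC)c4)c(OC)cc([C@H]2OC[C@H]3[C@@H]2CO[C@@H]3c2cc(OC)c(O[C@@H](CO)[C@@H](O[Si](C)(C)C(C)(C)C)c4ccc(O[C@H](CO)[C@H](O)c5ccc(O[Si](C(C)C)(C(C)C)C(C)C)c(OC)c5)c(OC)c4)c(OC)c2)cc1OC | intermediate
18 | penta(4-nitrobenzoate): esters on O-7 and O-9 of units A and C and on O-9 of unit B; unit A (7R,8S); unit B (7S,8S) 7-OTBS; unit C (7S,8R); two aryl OTIPS | c1(O[C@@H](COC(=O)c8ccc(cc8)[N+](=O)[O-])[C@H](OC(=O)c8ccc(cc8)[N+](=O)[O-])c4ccc(O[Si](C(C)C)(C(C)C)C(C)C)c(OC)c4)c(OC)cc([C@H]2OC[C@H]3[C@@H]2CO[C@@H]3c2cc(OC)c(O[C@@H](COC(=O)c8ccc(cc8)[N+](=O)[O-])[C@@H](O[Si](C)(C)C(C)(C)C)c4ccc(O[C@H](COC(=O)c8ccc(cc8)[N+](=O)[O-])[C@@H](OC(=O)c8ccc(cc8)[N+](=O)[O-])c5ccc(O[Si](C(C)C)(C(C)C)C(C)C)c(OC)c5)c(OC)c4)c(OC)c2)cc1OC | intermediate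
19 | trisilyl ether of the target: 4-O-TIPS on the aryl rings of units A and C, 7-O-TBS on unit B, all other OH free | c1(O[C@@H](CO)[C@H](O)c4ccc(O[Si](C(C)C)(C(C)C)C(C)C)c(OC)c4)c(OC)cc([C@H]2OC[C@H]3[C@@H]2CO[C@@H]3c2cc(OC)c(O[C@@H](CO)[C@@H](O[Si](C)(C)C(C)(C)C)c4ccc(O[C@H](CO)[C@@H](O)c5ccc(O[Si](C(C)C)(C(C)C)C(C)C)c(OC)c5)c(OC)c4)c(OC)c2)cc1OC | intermediate
20 | CNP0316493.3: (+)-syringaresinol 4-O-[erythro-(7R,8S)-guaiacylglycerol-8-yl] 4'-O-{threo-(7S,8S)-guaiacylglycerol-8-yl 4-O-[erythro-(7S,8R)-guaiacylglycerol-8-yl]} diether | COc1cc([C@@H](O)[C@H](CO)Oc2c(OC)cc([C@H]3OC[C@H]4[C@@H]3CO[C@@H]4c3cc(OC)c(O[C@@H](CO)[C@@H](O)c4ccc(O[C@H](CO)[C@@H](O)c5ccc(O)c(OC)c5)c(OC)c4)c(OC)c3)cc2OC)ccc1O | target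

**Totals**
Total step count: 11. Longest linear sequence: 9 steps (5 → 20 through steps 3–11; the branch 1 → 3 joining at step 4 is equally long).

**Three steps most likely to fail**

Step 9 (double Mitsunobu inversion). Two electron-rich benzylic carbinols in free 1,3-diols may ionise or suffer ester participation, giving retention or elimination. The fallback sets out from 17 and comes back at 20, replacing SN2 inversion by oxidation and chelation-controlled reduction. TBSCl (3.3 equiv) and imidazole in CH2Cl2 at 0 °C silylate only the three primary hydroxyls to give the tris(C9-silyl ether) F6. Dess–Martin periodinane buffered with NaHCO3 oxidises the two free benzylic alcohols to the diketone F7, which is used at once to avoid epimerisation at C8. Zn(BH4)2 in Et2O at −20 °C reduces both ketones through a zinc chelate between the carbonyl and the aryloxy oxygen, with hydride delivered anti to the CH2OTBS group, to give the erythro diol F8. TBAF/AcOH in THF then removes all six silyl groups and gives 20.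

Step 4 (first aldol). The boron enolate must be formed in the presence of a free hindered phenol, and the aldehyde carries its own enolisable imide. The fallback sets out from 7 and comes back at 11, protecting first instead of masking in the flask. TBSCl and imidazole in DMF convert 7 into the aryl silyl ether F1. Bu2BOTf (1.1 equiv) and iPr2NEt then give the Z-boron enolate F2, which adds to 3 at −78 °C to give the boron aldolate F3. Buffered H2O2 work-up releases the hydroxy imide F4, and TBSOTf/2,6-lutidine silylates O-7 of unit B to give 11.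

Step 6 (fluoride-triggered alkylation). Fluoride may attack the imides or induce β-elimination of the silyloxy group before the phenoxide is alkylated. The fallback sets out from 10 and comes back at 13, reversing the order of alkylation and silylation so that no fluoride is used. The free phenol of 10 is alkylated with 6 (K2CO3, NaI, acetone, rt, short reaction time to limit retro-aldol) to give the hydroxy tris-imide F5. TBSOTf/2,6-lutidine in CH2Cl2 at −78 °C then silylates O-7 of unit B and gives 13.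

**Further compounds**
F1 | step 4 | aryl silyl ether: 7 with core O-4 as TBS ether | CC(C)(C)[Si](C)(C)Oc1c(OC)cc([C@H]2OC[C@H]3[C@@H]2CO[C@@H]3c2cc(OC)c(OCC(=O)N6C(Cc7ccccc7)COC6=O)c(OC)c2)cc1OC
F2 | step 4 | Z-boron enolate of F1 (ArO cis to OBBu2) | CC(C)(C)[Si](C)(C)Oc1c(OC)cc([C@H]2OC[C@H]3[C@@H]2CO[C@@H]3c2cc(OC)c(O/C=C(\OB(CCCC)CCCC)N6C(Cc7ccccc7)COC6=O)c(OC)c2)cc1OC
F3 | step 4 | boron aldolate: F4 with O-7 of unit B as O–BBu2 | CC(C)(C)[Si](C)(C)Oc1c(OC)cc([C@H]2OC[C@H]3[C@@H]2CO[C@@H]3c2cc(OC)c(O[C@@H](C(=O)N6C(Cc7ccccc7)COC6=O)[C@@H](OB(CCCC)CCCC)c4ccc(OCC(=O)N6C(Cc7ccccc7)COC6=O)c(OC)c4)c(OC)c2)cc1OC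
F4 | step 4 | hydroxy imide: 10 with core O-4 as TBS ether, 7-OH of unit B free | CC(C)(C)[Si](C)(C)Oc1c(OC)cc([C@H]2OC[C@H]3[C@@H]2CO[C@@H]3c2cc(OC)c(O[C@@H](C(=O)N6C(Cc7ccccc7)COC6=O)[C@@H](O)c4ccc(OCC(=O)N6C(Cc7ccccc7)COC6=O)c(OC)c4)c(OC)c2)cc1OC
F5 | step 6 | hydroxy tris-imide: 13 with free 7-OH on unit B | O=C(COc1c(OC)cc([C@H]2OC[C@H]3[C@@H]2CO[C@@H]3c2cc(OC)c(O[C@@H](C(=O)N6C(Cc7ccccc7)COC6=O)[C@@H](O)c4ccc(OCC(=O)N6C(Cc7ccccc7)COC6=O)c(OC)c4)c(OC)c2)cc1OC)N1C(Cc2ccccc2)COC1=O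
F6 | step 9 | tris(C9-silyl ether): 17 with the three primary hydroxyls as TBS ethers | c1(O[C@@H](CO[Si](C)(C)C(C)(C)C)[C@@H](O)c4ccc(O[Si](C(C)C)(C(C)C)C(C)C)c(OC)c4)c(OC)cc([C@H]2OC[C@H]3[C@@H]2CO[C@@H]3c2cc(OC)c(O[C@@H](CO[Si](C)(C)C(C)(C)C)[C@@H](O[Si](C)(C)C(C)(C)C)c4ccc(O[C@H](CO[Si](C)(C)C(C)(C)C)[C@H](O)c5ccc(O[Si](C(C)C)(C(C)C)C(C)C)c(OC)c5)c(OC)c4)c(OC)c2)cc1OC
F7 | step 9 | diketone: F6 with C7 of units A and C oxidised to C=O | c1(O[C@@H](CO[Si](C)(C)C(C)(C)C)C(=O)c4ccc(O[Si](C(C)C)(C(C)C)C(C)C)c(OC)c4)c(OC)cc([C@H]2OC[C@H]3[C@@H]2CO[C@@H]3c2cc(OC)c(O[C@@H](CO[Si](C)(C)C(C)(C)C)[C@@H](O[Si](C)(C)C(C)(C)C)c4ccc(O[C@H](CO[Si](C)(C)C(C)(C)C)C(=O)c5ccc(O[Si](C(C)C)(C(C)C)C(C)C)c(OC)c5)c(OC)c4)c(OC)c2)cc1OC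
F8 | step 9 | erythro diol: F7 reduced to (7R) in unit A and (7S) in unit C, all silyl groups kept | c1(O[C@@H](CO[Si](C)(C)C(C)(C)C)[C@H](O)c4ccc(O[Si](C(C)C)(C(C)C)C(C)C)c(OC)c4)c(OC)cc([C@H]2OC[C@H]3[C@@H]2CO[C@@H]3c2cc(OC)c(O[C@@H](CO[Si](C)(C)C(C)(C)C)[C@@H](O[Si](C)(C)C(C)(C)C)c4ccc(O[C@H](CO[Si](C)(C)C(C)(C)C)[C@@H](O)c5ccc(O[Si](C(C)C)(C(C)C)C(C)C)c(OC)c5)c(OC)c4)c(OC)c2)cc1OC
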